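**Retrosynthetic overview**
- Target ⇒ ester cleavage at C8 gives 3α,4α-epoxyguaiane-8β,10α-diol plus O-acetylvanilloyl chloride; the oxirane ⇒ epoxidation of the 3-ene directed by the C10 hydroxyl.
- C8 carbinol and C7 ⇒ hydroxyl-directed ketone reduction and dissolving-metal enone reduction of a 10-oxygenated guaia-3,7(11)-dien-8-one; the 3-ene ⇒ dehydration of a 4-hydroxyguaiane.
- Five- and seven-membered rings ⇒ formed together through one C1–C5 bond: transannular cyclization of (4S,5S)-germacrone 4,5-epoxide with capture of the C10 cation, the germacrane → guaiane event of the presumed biogenesis.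
- Epoxide ⇒ catalyst-controlled asymmetric epoxidation of achiral germacrone.
- Ring order: ten-membered carbocycle (purchased) → both rings of the hydroazulene in one step → oxirane last.

Assumption: germacrone (the crystalline main constituent of zdravetz oil) and 4-acetoxy-3-methoxybenzoyl chloride are taken as purchasable starting materials; guaiane/germacrane numbering is used throughout.

**Step 1**
Reactants: 1 germacrone, (3E,7E)-3,7-dimethyl-10-(propan-2-ylidene)cyclodeca-3,7-dien-1-one
Product: 2 (4S,5S)-4,5-epoxygermacra-1(10)E,7(11)-dien-8-one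
Conditions: L-fructose-derived Shi ketone (1,2:4,5-di-O-isopropylidene-β-L-erythro-2,3-hexodiulo-2,6-pyranose, 30 mol %), KHSO5 (as 2KHSO5·KHSO4·K2SO4, 1.2 equiv), K2CO3, Bu4NHSO4 (cat.), MeCN/(MeO)2CH2, aq. Na2B4O7 buffer, 0 °C; chromatography, recrystallisation
Reagents that add atoms: potassium peroxymonosulfate KHSO5, [K+].[O-]S(=O)(=O)OO
Why: Shi asymmetric epoxidation (chiral dioxirane, spiro transition state) suits trans-trisubstituted alkenes, the enone alkene is too electron-poor to react, C4=C5 is the more nucleophilic ring alkene (C1=C10 lies β,γ to the ketone), and because the planar-chiral conformers of 1 interconvert fast the catalyst alone fixes C4 and C5 as 4S,5S by attack on the outer face.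

**Step 2**
Reactants: 2 (4S,5S)-4,5-epoxygermacra-1(10)E,7(11)-dien-8-one
Product: 3 (1R,4S,5S,10R)-4-hydroxy-8-oxoguai-7(11)-en-10-yl formate
Conditions: HCO2H (98 %), CH2Cl2, −10 → 0 °C; cold aq. NaHCO3
Reagents that add atoms: formic acid, O=CO
Why: Epoxide-initiated transannular cation–olefin cyclization in which C1 of the E-configured C1=C10 alkene opens the protonated epoxide at C5 from inside the ring with inversion and formic acid traps the tertiary C10 cation on the outer face (anti addition), setting C1 (R, 1αH), C5 (S, 5βH) and C10 (R, 10α-O) with the trans ring fusion expected from the conformer that has C14 and C15 on opposite ring faces, while the formate keeps the C10 oxygen distinct from the free C4 hydroxyl.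

**Step 3**
Reactants: 3 (1R,4S,5S,10R)-4-hydroxy-8-oxoguai-7(11)-en-10-yl formate
Product: 4 (1R,5S,10R)-8-oxoguaia-3,7(11)-dien-10-yl formate
Conditions: Martin sulfurane Ph2S[OC(CF3)2Ph]2 (1.5 equiv), CH2Cl2, −20 °C → rt
Reagents that add atoms: none
Why: Martin sulfurane dehydration of the only free (tertiary) alcohol through its alkoxysulfonium salt proceeds by anti elimination, H5 is syn to the leaving group and cannot be used, so H3 is lost to give the endocyclic trisubstituted 3-ene (the usual outcome for 4-hydroxyguaianes) under neutral conditions that spare the β-formyloxy ketone.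

**Step 4**
Reactants: 4 (1R,5S,10R)-8-oxoguaia-3,7(11)-dien-10-yl formate
Product: 6 (1R,5S,7R,10R)-10-hydroxyguai-3-en-8-one, via dilithium enolate alkoxide 5 (not isolated)
Conditions: Li (6 equiv), liq. NH3/THF, t-BuOH (1 equiv), −78 → −33 °C; solid NH4Cl, −78 °C
Reagents that add atoms: none
Why: Dissolving-metal (Birch-type) conjugate reduction of the tetrasubstituted enone leaves the isolated 3-ene untouched, the formate is removed by ammonolysis in the same flask, and kinetic C-protonation of enolate 5 on the α-face (the face of the C10 oxygen, which relays the proton, and opposite the C14 methyl) gives the 7R centre with H7α and the isopropyl group β.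

**Step 5**
Reactants: 6 (1R,5S,7R,10R)-10-hydroxyguai-3-en-8-one
Product: 7 (1R,5S,7R,8R,10R)-guai-3-ene-8,10-diol
Conditions: Me4NBH(OAc)3 (5 equiv), MeCN/AcOH (1:1), −30 → −20 °C
Reagents that add atoms: none
Why: Evans–Saksena hydroxyl-directed reduction, in which the C10 alkoxy(diacetoxy)borohydride delivers hydride intramolecularly to the α-face of the C8 ketone and so gives the 1,3-anti diol with 8R configuration (8β-OH, cis to the isopropyl group).

**Step 6**
Reactants: 7 (1R,5S,7R,8R,10R)-guai-3-ene-8,10-diol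
Product: 8 (1R,3R,4S,5S,7R,8R,10R)-3,4-epoxyguaiane-8,10-diol
Conditions: VO(acac)2 (5 mol %), t-BuOOH (1.5 equiv, decane), CH2Cl2, 0 °C → rt
Reagents that add atoms: tert-butyl hydroperoxide, CC(C)(C)OO
Why: Hydroxyl-directed vanadium-catalysed epoxidation (Sharpless–Michaelson type), in which the α-oriented bishomoallylic C10 alkoxide holds the vanadium tert-butylperoxide under the five-membered ring so that oxygen is delivered to the α-face of the only alkene, setting C3 (R) and C4 (S).

**Step 7**
Reactants: 8 (1R,3R,4S,5S,7R,8R,10R)-3,4-epoxyguaiane-8,10-diol, 9 4-acetoxy-3-methoxybenzoyl chloride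
Product: 11 (1R,3R,4S,5S,7R,8R,10R)-3,4-epoxy-10-hydroxyguaian-8-yl 4-hydroxy-3-methoxybenzoate (target), via acetyl-protected ester 10 (not isolated)
Conditions: 9 (1.5 equiv), Et3N, DMAP (0.2 equiv), CH2Cl2, 0 °C → rt; then pyrrolidine (3 equiv), 0 °C
Reagents that add atoms: none
Why: DMAP-catalysed acylation takes place only at the secondary C8 hydroxyl (the C10 hydroxyl is tertiary), and pyrrolidine then removes the much more reactive aryl acetate by aminolysis without touching the alkyl benzoate or the epoxide, so no stereocentre is affected.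

**Compound list**
1 | germacrone, (3E,7E)-3,7-dimethyl-10-(propan-2-ylidene)cyclodeca-3,7-dien-1-one (achiral) | O=C1C/C(C)=C/CC/C(C)=C/CC1=C(C)C | starting material
2 | (4S,5S)-4,5-epoxygermacra-1(10)E,7(11)-dien-8-one (trans-epoxide) | O=C1C/C(C)=C/CC[C@]2(C)O[C@H]2CC1=C(C)C | intermediate
3 | (1R,4S,5S,10R)-4-hydroxy-8-oxoguai-7(11)-en-10-yl formate (1αH,5βH; 4β-OH; 10α-formyloxy) | O=C1C[C@@](C)(OC=O)[C@@H]2CC[C@](C)(O)[C@H]2CC1=C(C)C | intermediate
4 | (1R,5S,10R)-8-oxoguaia-3,7(11)-dien-10-yl formate | O=C1C[C@@](C)(OC=O)[C@@H]2CC=C(C)[C@H]2CC1=C(C)C | intermediate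
5 | dilithium (1R,5S,10R)-guaia-3,7-diene-8,10-diolate (C7=C8 enolate, C10 alkoxide) | [Li+].[Li+].[O-]C=1C[C@@](C)([O-])[C@@H]2CC=C(C)[C@H]2CC=1C(C)C | intermediate
6 | (1R,5S,7R,10R)-10-hydroxyguai-3-en-8-one (7β-isopropyl; 10α-OH) | O=C1C[C@@](C)(O)[C@@H]2CC=C(C)[C@H]2C[C@@H]1C(C)C | intermediate
7 | (1R,5S,7R,8R,10R)-guai-3-ene-8,10-diol (8β-OH; 10α-OH) | O[C@@H]1C[C@@](C)(O)[C@@H]2CC=C(C)[C@H]2C[C@@H]1C(C)C | intermediate
8 | (1R,3R,4S,5S,7R,8R,10R)-3,4-epoxyguaiane-8,10-diol (3α,4α-epoxide) | O[C@@H]1C[C@@](C)(O)[C@@H]2C[C@H]3O[C@@]3(C)[C@H]2C[C@@H]1C(C)C | intermediate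
9 | 4-acetoxy-3-methoxybenzoyl chloride | CC(=O)Oc1ccc(C(=O)Cl)cc1OC | starting material
10 | (1R,3R,4S,5S,7R,8R,10R)-3,4-epoxy-10-hydroxyguaian-8-yl 4-acetoxy-3-methoxybenzoate | COc1cc(C(=O)O[C@@H]2C[C@@](C)(O)[C@@H]3C[C@H]4O[C@@]4(C)[C@H]3C[C@@H]2C(C)C)ccc1OC(C)=O | intermediate
11 | (1R,3R,4S,5S,7R,8R,10R)-3,4-epoxy-10-hydroxyguaian-8-yl 4-hydroxy-3-methoxybenzoate | COc1cc(C(=O)O[C@@H]2C[C@@](C)(O)[C@@H]3C[C@H]4O[C@@]4(C)[C@H]3C[C@@H]2C(C)C)ccc1O | target

**Totals**
Total step count: 7. Longest linear sequence: 7 steps (1 → 11).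

**Steps most likely to fail, with fallbacks**

Step 2 (transannular cyclization). The C10 cation may lose a proton instead of being trapped by formate, and the ring fusion or the C10 configuration may come out wrong. The fallback sets out from 2 and accepts the elimination. Catalytic TsOH·H2O in CH2Cl2 lets the cation collapse into conjugation to give (1R,4S,5S)-4-hydroxyguaia-7(11),9-dien-8-one F1. Martin sulfurane dehydrates its single hydroxyl to (1R,5S)-guaia-3,7(11),9-trien-8-one F2. Nucleophilic (Weitz–Scheffer) epoxidation with H2O2/NaOH in MeOH at the less hindered, α-unsubstituted 9-ene then gives (1R,5S,9S,10S)-9,10-epoxyguaia-3,7(11)-dien-8-one F3. Li in NH3 opens the α,β-epoxy ketone reductively to the C10 carbinol and reduces the remaining enone in the same operation, so the route is rejoined at 6.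

Step 4 (C7 configuration by enolate protonation). Protonation may occur on the β-face or the centre may epimerise. The fallback sets out from 4 and replaces protonation by hydroxyl-directed hydrogenation. NH3 in MeOH removes the formate to give (1R,5S,10R)-10-hydroxyguaia-3,7(11)-dien-8-one F4. VO(acac)2/t-BuOOH epoxidises the 3-ene (the enone alkene is inert) to (1R,3R,4S,5S,10R)-3,4-epoxy-10-hydroxyguai-7(11)-en-8-one F5. [Ir(cod)(PCy3)(py)]PF6 under H2 in CH2Cl2, anchored on the α-oriented C10 hydroxyl, delivers hydrogen to the α-face of the now only alkene and gives (1R,3R,4S,5S,7R,10R)-3,4-epoxy-10-hydroxyguaian-8-one F6. Reduction with Me4NBH(OAc)3 then returns to the route at 8.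

Step 6 (face of epoxidation). If direction by the tertiary bishomoallylic hydroxyl is too weak, the β-epoxide will form, since the β-face is the sterically more open one. The fallback sets out from 7 and uses that steric preference. NBS in aqueous acetone places bromine on the β-face and water opens the bromonium ion at the tertiary carbon from the α-face, giving (1R,3S,4S,5S,7R,8R,10R)-3-bromoguaiane-4,8,10-triol F7. K2CO3 in MeOH closes the oxirane by backside displacement of bromide, which puts the oxygen on the α-face and rejoins the route at 8.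

**Further compounds**
F1 | step 2 | (1R,4S,5S)-4-hydroxyguaia-7(11),9-dien-8-one | O=C1C=C(C)[C@@H]2CC[C@](C)(O)[C@H]2CC1=C(C)C
F2 | step 2 | (1R,5S)-guaia-3,7(11),9-trien-8-one | O=C1C=C(C)[C@@H]2CC=C(C)[C@H]2CC1=C(C)C
F3 | step 2 | (1R,5S,9S,10S)-9,10-epoxyguaia-3,7(11)-dien-8-one | O=C1[C@H]3O[C@@]3(C)[C@@H]2CC=C(C)[C@H]2CC1=C(C)C
F4 | step 4 | (1R,5S,10R)-10-hydroxyguaia-3,7(11)-dien-8-one | O=C1C[C@@](C)(O)[C@@H]2CC=C(C)[C@H]2CC1=C(C)C
F5 | step 4 | (1R,3R,4S,5S,10R)-3,4-epoxy-10-hydroxyguai-7(11)-en-8-one | O=C1C[C@@](C)(O)[C@@H]2C[C@H]3O[C@@]3(C)[C@H]2CC1=C(C)C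
F6 | step 4 | (1R,3R,4S,5S,7R,10R)-3,4-epoxy-10-hydroxyguaian-8-one | O=C1C[C@@](C)(O)[C@@H]2C[C@H]3O[C@@]3(C)[C@H]2C[C@@H]1C(C)C
F7 | step 6 | (1R,3S,4S,5S,7R,8R,10R)-3-bromoguaiane-4,8,10-triol | O[C@@H]1C[C@@](C)(O)[C@@H]2C[C@H](Br)[C@@](C)(O)[C@H]2C[C@@H]1C(C)C
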